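**Strategy**

Ring A carries an oxygen on C8a and a ketone on the adjacent C8, between the C7 oxygen and the C4a substituent. Both bonds are disconnected at once, back to a C8–C8a aryne and 3-phenylpropanoic acid: in one operation the acid oxygen is fixed on C8a and its acyl carbon on C8, the C7 methoxy group deciding the orientation. The precursor is an ortho-silyl aryl triflate (Me3Si on C8a, triflate on C8) that already holds the (S)-configured C4 centre, the 4-methoxyphenyl group and the methyl propanoate arm, installed by rhodium-catalysed asymmetric conjugate arylation. Lactonization and demethylation then finish the target.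

Key step: step 8

Remark on numbering: ring A is numbered as in the chroman-2-one target (C4a, C5 to C8, C8a) throughout; the target is (4S).

Assumption: the (R,R) antipode of the diene in step 6 is taken as the one that delivers the aryl group to the Re face of C-β; should the sense on this substrate be the opposite, the equally accessible (S,S) antipode is used.

**Route**

Step 1
Reactants: 1 5-bromo-2,4-dimethoxybenzaldehyde
Product: 2 bromo acetal 2-(5-bromo-2,4-dimethoxyphenyl)-1,3-dioxolane
Conditions: ethylene glycol (5 equiv), p-TsOH·H2O (5 mol %), toluene, reflux, Dean–Stark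
Reagents that add atoms: ethylene glycol, OCCO
Why: Acid-catalysed acetalization with azeotropic removal of water masks the aldehyde against the organolithium reagents of steps 2 and 4, and the electron-rich dioxolane is released again by dilute acid.

Step 2
Reactants: 2 bromo acetal 2-(5-bromo-2,4-dimethoxyphenyl)-1,3-dioxolane
Product: 5 acetal phenol 5-(1,3-dioxolan-2-yl)-2,4-dimethoxyphenol, via aryllithium 3 (not isolated), via lithium aryltrimethoxyborate 4 (not isolated)
Conditions: n-BuLi (1.1 equiv), THF, −78 °C; B(OMe)3 (1.5 equiv), −78 → 0 °C; 30% aq H2O2, aq NaOH, 0 °C → rt; neutral work-up (NH4Cl, Na2S2O3)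
Reagents that add atoms: hydrogen peroxide, OO (the phenol oxygen of 5); trimethyl borate, COB(OC)OC, and n-butyllithium, [Li]CCCC (atoms held only in 3 and 4)
Why: Bromine–lithium exchange outruns any deprotonation at −78 °C, the aryllithium is borylated and the C–B bond is oxidised in place by basic hydrogen peroxide (lithiation–borylation–oxidation), conditions to which the acetal is inert.

Step 3
Reactants: 5 acetal phenol 5-(1,3-dioxolan-2-yl)-2,4-dimethoxyphenol
Product: 6 carbamate 5-(1,3-dioxolan-2-yl)-2,4-dimethoxyphenyl N-(propan-2-yl)carbamate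
Conditions: i-PrNCO (1.3 equiv), Et3N (0.2 equiv), CH2Cl2, rt
Reagents that add atoms: isopropyl isocyanate, CC(C)N=C=O
Why: Base-catalysed addition of the phenol to the isocyanate (carbamoylation) gives a secondary carbamate that serves as directing group in step 4 and as a phenol mask that can later be removed without touching an ester.

Step 4
Reactants: 6 carbamate 5-(1,3-dioxolan-2-yl)-2,4-dimethoxyphenyl N-(propan-2-yl)carbamate
Product: 10 silyl aldehyde 3-formyl-4,6-dimethoxy-2-(trimethylsilyl)phenyl N-(propan-2-yl)carbamate, via N-silyl carbamate 7 (not isolated), via C-lithio N-silyl carbamate 8 (not isolated), via C-silyl N-silyl carbamate 9 (not isolated)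
Conditions: TBSOTf (1.1 equiv), TMEDA (1.1 equiv), Et2O, 0 °C → rt; TMEDA (2 equiv), n-BuLi (2 equiv), −78 °C; Me3SiCl (3.5 equiv), −78 °C → rt; then 2 M aq HCl, THF, rt
Reagents that add atoms: chlorotrimethylsilane, C[Si](C)(C)Cl (SiMe3 of 10); water, O (aldehyde oxygen of 10); tert-butyldimethylsilyl triflate, CC(C)(C)[Si](C)(C)OS(=O)(=O)C(F)(F)F, and n-butyllithium, [Li]CCCC (atoms held only in 7 to 9)
Why: Directed ortho-metalation: after N-silylation in the flask the carbamate steers n-BuLi/TMEDA to its only free ortho carbon, which is also flanked by the coordinating dioxolane and should be lithiated much faster at −78 °C than the C–H between the two methoxy groups; Me3SiCl traps the anion, and the acidic work-up removes the N-silyl group and the acetal while the C–Si bond, meta to both methoxy groups, resists protodesilylation.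

Step 5
Reactants: 10 silyl aldehyde 3-formyl-4,6-dimethoxy-2-(trimethylsilyl)phenyl N-(propan-2-yl)carbamate; 11 methyl (triphenylphosphoranylidene)acetate
Product: 12 enoate methyl (2E)-3-[4,6-dimethoxy-3-{[(propan-2-yl)carbamoyl]oxy}-2-(trimethylsilyl)phenyl]prop-2-enoate
Conditions: 11 (1.5 equiv), toluene, 100 °C
Reagents that add atoms: none
Why: Wittig olefination with a stabilised, non-basic ylide should give the (E)-enoate and leaves the base-sensitive N–H carbamate untouched.

Step 6
Reactants: 12 enoate methyl (2E)-3-[4,6-dimethoxy-3-{[(propan-2-yl)carbamoyl]oxy}-2-(trimethylsilyl)phenyl]prop-2-enoate; 13 4-methoxyphenylboronic acid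
Product: 14 diaryl ester methyl (3S)-3-[4,6-dimethoxy-3-{[(propan-2-yl)carbamoyl]oxy}-2-(trimethylsilyl)phenyl]-3-(4-methoxyphenyl)propanoate
Conditions: Rh(acac)(C2H4)2 (5 mol %), (R,R)-Ph-bod* [(1R,4R)-2,5-diphenylbicyclo[2.2.2]octa-2,5-diene] (5.5 mol %), 13 (3 equiv), 1,4-dioxane/H2O 10:1, 80 °C
Reagents that add atoms: none
Why: Rhodium-catalysed asymmetric conjugate arylation (Hayashi–Miyaura reaction): the aryl–rhodium species bearing the C2-symmetric diene inserts the enoate with delivery of the 4-methoxyphenyl group to the Re face of C-β (priorities ring A > C-α > H), which sets C4 as (S), and the base-free aqueous medium spares the carbamate, the ester and the C–Si bond.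

Step 7
Reactants: 14 diaryl ester methyl (3S)-3-[4,6-dimethoxy-3-{[(propan-2-yl)carbamoyl]oxy}-2-(trimethylsilyl)phenyl]-3-(4-methoxyphenyl)propanoate
Product: 16 silyl triflate methyl (3S)-3-[4,6-dimethoxy-3-(trifluoromethanesulfonyloxy)-2-(trimethylsilyl)phenyl]-3-(4-methoxyphenyl)propanoate, via free phenol 15 (not isolated)
Conditions: DBU (1.5 equiv), Et2NH (1.3 equiv), MeCN, 40 °C; then PhNTf2 (1.5 equiv), 40 °C
Reagents that add atoms: N-phenylbis(trifluoromethanesulfonimide), O=S(=O)(N(c1ccccc1)S(=O)(=O)C(F)(F)F)C(F)(F)F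
Why: E1cB cleavage of the secondary carbamate by DBU releases isopropyl isocyanate (scavenged by Et2NH) and the hindered phenoxide, which PhNTf2 sulfonylates in the same flask (carbamate-to-triflate exchange) without affecting the remote ester or the stereocentre.

Step 8
Reactants: 16 silyl triflate methyl (3S)-3-[4,6-dimethoxy-3-(trifluoromethanesulfonyloxy)-2-(trimethylsilyl)phenyl]-3-(4-methoxyphenyl)propanoate; 17 3-phenylpropanoic acid
Product: 19 hydroxy ketone methyl (3S)-3-[2-hydroxy-4,6-dimethoxy-3-(3-phenylpropanoyl)phenyl]-3-(4-methoxyphenyl)propanoate, via C8–C8a aryne 18 (not isolated)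
Conditions: CsF (4 equiv), 17 (1.5 equiv), THF, 125 °C, sealed tube; aq NH4Cl work-up
Reagents that add atoms: none
Why: Fluoride attacks silicon on C8a and triflate leaves from C8, giving the C8–C8a aryne 18. The C7 methoxy group next to C8 withdraws inductively and distorts the aryne, so the cesium carboxylate oxygen bonds to the more electrophilic C8a and the negative charge develops on C8, where it is best stabilised. The C8 aryl anion then attacks the carbonyl carbon of the neighbouring O-acyl group through a four-membered transition state, and collapse of the tetrahedral intermediate moves the acyl group to C8 and frees the C8a phenoxide; the closest known reaction type is fluoride-induced aryne insertion into the C–O bond of carboxylic acids to give ortho-hydroxyaryl ketones. No ring is closed and no stereocentre is formed, and C4 is carried through unchanged because it is not acidic under these conditions. The step needs oxygen attack at C8a and not C8, secured by the C7 methoxy group against the steric bias of the C4a substituent, and acyl migration ahead of protonation of the anion, favoured by the high temperature in THF. The chelated ortho-acyl phenoxide formed is a poor nucleophile, so it should neither add to a second aryne nor close onto the methyl ester under these basic conditions.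

Step 9
Reactants: 19 hydroxy ketone methyl (3S)-3-[2-hydroxy-4,6-dimethoxy-3-(3-phenylpropanoyl)phenyl]-3-(4-methoxyphenyl)propanoate
Product: 20 trimethyl ether lactone (4S)-5,7-dimethoxy-4-(4-methoxyphenyl)-8-(3-phenylpropanoyl)-3,4-dihydro-2H-chromen-2-one
Conditions: p-TsOH·H2O (20 mol %), toluene, 110 °C, 4 Å molecular sieves
Reagents that add atoms: none
Why: Acid-catalysed intramolecular transesterification (lactonization) of the C8a phenol onto the methyl ester closes the six-membered lactone, driven by removal of methanol, and is done while O5 is still methylated so that only the C8a oxygen can close the ring.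

Step 10
Reactants: 20 trimethyl ether lactone (4S)-5,7-dimethoxy-4-(4-methoxyphenyl)-8-(3-phenylpropanoyl)-3,4-dihydro-2H-chromen-2-one
Product: 21 target (4S)-5,7-dihydroxy-4-(4-hydroxyphenyl)-8-(3-phenylpropanoyl)-3,4-dihydro-2H-chromen-2-one
Conditions: BBr3 (8 equiv), CH2Cl2, −78 °C → rt; then ice–water
Reagents that add atoms: none
Why: Lewis-acid ether cleavage: BBr3 binds each methoxy oxygen and bromide removes the methyl group, the chelated C7 ether first, while the aryl lactone, the ketone and the C4 stereocentre (not epimerisable by enolization) are expected to survive at low temperature.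

**Compound list**

1 | 5-bromo-2,4-dimethoxybenzaldehyde | COc1cc(OC)c(C=O)cc1Br | starting material
2 | 2-(5-bromo-2,4-dimethoxyphenyl)-1,3-dioxolane | COc1cc(OC)c(C2OCCO2)cc1Br | intermediate
3 | [5-(1,3-dioxolan-2-yl)-2,4-dimethoxyphenyl]lithium | [Li]c1cc(C2OCCO2)c(OC)cc1OC | intermediate (not isolated)
4 | lithium [5-(1,3-dioxolan-2-yl)-2,4-dimethoxyphenyl]trimethoxyborate | [Li+].CO[B-](OC)(OC)c1cc(C2OCCO2)c(OC)cc1OC | intermediate (not isolated)
5 | 5-(1,3-dioxolan-2-yl)-2,4-dimethoxyphenol | COc1cc(OC)c(C2OCCO2)cc1O | intermediate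
6 | 5-(1,3-dioxolan-2-yl)-2,4-dimethoxyphenyl N-(propan-2-yl)carbamate | COc1cc(OC)c(C2OCCO2)cc1OC(=O)NC(C)C | intermediate
7 | 5-(1,3-dioxolan-2-yl)-2,4-dimethoxyphenyl N-(tert-butyldimethylsilyl)-N-(propan-2-yl)carbamate | COc1cc(OC)c(C2OCCO2)cc1OC(=O)N(C(C)C)[Si](C)(C)C(C)(C)C | intermediate (not isolated)
8 | [2-{[N-(tert-butyldimethylsilyl)-N-(propan-2-yl)carbamoyl]oxy}-6-(1,3-dioxolan-2-yl)-3,5-dimethoxyphenyl]lithium | COc1cc(OC)c(C2OCCO2)c([Li])c1OC(=O)N(C(C)C)[Si](C)(C)C(C)(C)C | intermediate (not isolated)
9 | 3-(1,3-dioxolan-2-yl)-4,6-dimethoxy-2-(trimethylsilyl)phenyl N-(tert-butyldimethylsilyl)-N-(propan-2-yl)carbamate | COc1cc(OC)c(C2OCCO2)c([Si](C)(C)C)c1OC(=O)N(C(C)C)[Si](C)(C)C(C)(C)C | intermediate (not isolated)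
10 | 3-formyl-4,6-dimethoxy-2-(trimethylsilyl)phenyl N-(propan-2-yl)carbamate | COc1cc(OC)c(C=O)c([Si](C)(C)C)c1OC(=O)NC(C)C | intermediate
11 | methyl (triphenylphosphoranylidene)acetate | COC(=O)C=P(c1ccccc1)(c1ccccc1)c1ccccc1 | starting material
12 | methyl (2E)-3-[4,6-dimethoxy-3-{[(propan-2-yl)carbamoyl]oxy}-2-(trimethylsilyl)phenyl]prop-2-enoate | COC(=O)/C=C/c1c(OC)cc(OC)c(OC(=O)NC(C)C)c1[Si](C)(C)C | intermediate
13 | 4-methoxyphenylboronic acid | COc1ccc(B(O)O)cc1 | starting material
14 | methyl (3S)-3-[4,6-dimethoxy-3-{[(propan-2-yl)carbamoyl]oxy}-2-(trimethylsilyl)phenyl]-3-(4-methoxyphenyl)propanoate | COC(=O)C[C@@H](c1ccc(OC)cc1)c1c(OC)cc(OC)c(OC(=O)NC(C)C)c1[Si](C)(C)C | intermediate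
15 | methyl (3S)-3-[3-hydroxy-4,6-dimethoxy-2-(trimethylsilyl)phenyl]-3-(4-methoxyphenyl)propanoate | COC(=O)C[C@@H](c1ccc(OC)cc1)c1c(OC)cc(OC)c(O)c1[Si](C)(C)C | intermediate (not isolated)
16 | methyl (3S)-3-[4,6-dimethoxy-3-(trifluoromethanesulfonyloxy)-2-(trimethylsilyl)phenyl]-3-(4-methoxyphenyl)propanoate | COC(=O)C[C@@H](c1ccc(OC)cc1)c1c(OC)cc(OC)c(OS(=O)(=O)C(F)(F)F)c1[Si](C)(C)C | intermediate
17 | 3-phenylpropanoic acid | OC(=O)CCc1ccccc1 | starting material
18 | methyl (3S)-3-(2,3-didehydro-4,6-dimethoxyphenyl)-3-(4-methoxyphenyl)propanoate (C8–C8a aryne) | COC(=O)C[C@@H](c1ccc(OC)cc1)C1=C(OC)C=C(OC)C#C1 | intermediate (not isolated)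
19 | methyl (3S)-3-[2-hydroxy-4,6-dimethoxy-3-(3-phenylpropanoyl)phenyl]-3-(4-methoxyphenyl)propanoate | COC(=O)C[C@@H](c1ccc(OC)cc1)c1c(OC)cc(OC)c(C(=O)CCc2ccccc2)c1O | intermediate
20 | (4S)-5,7-dimethoxy-4-(4-methoxyphenyl)-8-(3-phenylpropanoyl)-3,4-dihydro-2H-chromen-2-one | O=C1C[C@@H](c2ccc(OC)cc2)c2c(OC)cc(OC)c(C(=O)CCc3ccccc3)c2O1 | intermediate
21 | (4S)-5,7-dihydroxy-4-(4-hydroxyphenyl)-8-(3-phenylpropanoyl)-3,4-dihydro-2H-chromen-2-one | O=C1C[C@@H](c2ccc(O)cc2)c2c(O)cc(O)c(C(=O)CCc3ccccc3)c2O1 | target

**Step count and risks**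

Total steps: 10. Longest linear sequence: 10 steps (1 to 21); 11, 13 and 17 are bought.

Steps most likely to fail:

Step 8. The C8 aryl anion may be protonated before the acyl group has migrated, so that the acid ends as an aryl ester. The carboxylate may also be kept off the crowded C8a and bond to C8, which reverses the pattern. The fallback gives up the aryne and fixes the oxygen/acyl pair on the arene before the stereocentre exists. 3-Phenylpropanoic acid 17 acylates 3,5-dimethoxyphenol in BF3·OEt2 at 80 °C (Friedel–Crafts acylation; the chelated ortho-hydroxy ketone is the stable isomer) to give 1-(2-hydroxy-4,6-dimethoxyphenyl)-3-phenylpropan-1-one F1. Magnesium-mediated ortho-formylation (MgCl2, Et3N, paraformaldehyde, MeCN, reflux) is delivered through the magnesium phenoxide to the only free carbon next to the hydroxyl and gives 2-hydroxy-4,6-dimethoxy-3-(3-phenylpropanoyl)benzaldehyde F2. Wittig reaction with ylide 11 in N,N-diethylaniline at reflux gives methyl (2E)-3-[2-hydroxy-4,6-dimethoxy-3-(3-phenylpropanoyl)phenyl]prop-2-enoate F3, which should isomerise and lactonise at that temperature to 5,7-dimethoxy-8-(3-phenylpropanoyl)-2H-chromen-2-one F4. Rhodium-catalysed asymmetric conjugate addition of boronic acid 13 to this coumarin (Rh(acac)(C2H4)2, (S)-SEGPHOS, dioxane/H2O, 60 °C; antipode assigned by the same reasoning as in step 6) should give lactone 20, where the route is rejoined for step 10.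

Step 6. The twisted ring A shields C-β on both faces with its methoxy and trimethylsilyl groups, so insertion may be slow enough for protodeboronation of 13 to take over, and facial discrimination may be weak. The fallback makes the C3–C4 bond by trapping a cation and separates the enantiomers. Aldehyde 10 is arylated at the carbonyl carbon with 13 (Rh(acac)(CO)2, 1,1'-bis(diphenylphosphino)ferrocene, DME/H2O, 80 °C) to give racemic 3-[hydroxy(4-methoxyphenyl)methyl]-4,6-dimethoxy-2-(trimethylsilyl)phenyl N-(propan-2-yl)carbamate F5. This doubly activated benzhydrol is ionised with Bi(OTf)3 (5 mol %) in CH2Cl2 at −20 °C in the presence of 1-methoxy-1-(trimethylsilyloxy)ethene; the planar cation is captured by the silyl ketene acetal (SN1 alkylation) to give racemic methyl 3-[4,6-dimethoxy-3-{[(propan-2-yl)carbamoyl]oxy}-2-(trimethylsilyl)phenyl]-3-(4-methoxyphenyl)propanoate F6. Preparative supercritical-fluid chromatography on a chiral stationary phase separates 14 from methyl (3R)-3-[4,6-dimethoxy-3-{[(propan-2-yl)carbamoyl]oxy}-2-(trimethylsilyl)phenyl]-3-(4-methoxyphenyl)propanoate F7, and the route is rejoined at 14.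

Step 4. Deprotonation may occur at the C–H between the two methoxy groups instead of next to the carbamate, and the silyl triflate used to protect nitrogen may open the dioxolane. The fallback uses a tertiary carbamate as directing group, so no silyl triflate is needed. Phenol 5 is treated with ClC(O)NEt2 and K2CO3 in MeCN at reflux to give 5-(1,3-dioxolan-2-yl)-2,4-dimethoxyphenyl N,N-diethylcarbamate F8. Directed ortho-metalation with s-BuLi/TMEDA in THF at −78 °C and quenching with Me3SiCl gives 3-(1,3-dioxolan-2-yl)-4,6-dimethoxy-2-(trimethylsilyl)phenyl N,N-diethylcarbamate F9. LiAlH4 in THF cleaves the carbamate to 3-(1,3-dioxolan-2-yl)-4,6-dimethoxy-2-(trimethylsilyl)phenol F10, and the 1 M HCl work-up opens the acetal to 3-hydroxy-4,6-dimethoxy-2-(trimethylsilyl)benzaldehyde F11. Carbamoylation with i-PrNCO/Et3N in CH2Cl2 then gives aldehyde 10, where the route is rejoined.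

Further compounds
F1 | step 8 | 1-(2-hydroxy-4,6-dimethoxyphenyl)-3-phenylpropan-1-one | COc1cc(O)c(C(=O)CCc2ccccc2)c(OC)c1
F2 | step 8 | 2-hydroxy-4,6-dimethoxy-3-(3-phenylpropanoyl)benzaldehyde | COc1cc(OC)c(C(=O)CCc2ccccc2)c(O)c1C=O
F3 | step 8 | methyl (2E)-3-[2-hydroxy-4,6-dimethoxy-3-(3-phenylpropanoyl)phenyl]prop-2-enoate | COC(=O)/C=C/c1c(OC)cc(OC)c(C(=O)CCc2ccccc2)c1O
F4 | step 8 | 5,7-dimethoxy-8-(3-phenylpropanoyl)-2H-chromen-2-one | O=c1ccc2c(OC)cc(OC)c(C(=O)CCc3ccccc3)c2o1
F5 | step 6 | racemic 3-[hydroxy(4-methoxyphenyl)methyl]-4,6-dimethoxy-2-(trimethylsilyl)phenyl N-(propan-2-yl)carbamate | COc1ccc(C(O)c2c(OC)cc(OC)c(OC(=O)NC(C)C)c2[Si](C)(C)C)cc1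
F6 | step 6 | racemic methyl 3-[4,6-dimethoxy-3-{[(propan-2-yl)carbamoyl]oxy}-2-(trimethylsilyl)phenyl]-3-(4-methoxyphenyl)propanoate | COC(=O)CC(c1ccc(OC)cc1)c1c(OC)cc(OC)c(OC(=O)NC(C)C)c1[Si](C)(C)C
F7 | step 6 | methyl (3R)-3-[4,6-dimethoxy-3-{[(propan-2-yl)carbamoyl]oxy}-2-(trimethylsilyl)phenyl]-3-(4-methoxyphenyl)propanoate | COC(=O)C[C@H](c1ccc(OC)cc1)c1c(OC)cc(OC)c(OC(=O)NC(C)C)c1[Si](C)(C)C
F8 | step 4 | 5-(1,3-dioxolan-2-yl)-2,4-dimethoxyphenyl N,N-diethylcarbamate | CCN(CC)C(=O)Oc1cc(C2OCCO2)c(OC)cc1OC
F9 | step 4 | 3-(1,3-dioxolan-2-yl)-4,6-dimethoxy-2-(trimethylsilyl)phenyl N,N-diethylcarbamate | CCN(CC)C(=O)Oc1c(OC)cc(OC)c(C2OCCO2)c1[Si](C)(C)C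
F10 | step 4 | 3-(1,3-dioxolan-2-yl)-4,6-dimethoxy-2-(trimethylsilyl)phenol | COc1cc(OC)c(C2OCCO2)c([Si](C)(C)C)c1O
F11 | step 4 | 3-hydroxy-4,6-dimethoxy-2-(trimethylsilyl)benzaldehyde | COc1cc(OC)c(C=O)c([Si](C)(C)C)c1O
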